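## Structural features

The target is a 2,3-trans dihydroflavonol: an aromatic ring A fused to a dihydropyranone ring C, with a 4-hydroxy-3-methoxyphenyl ring B on C2. Ring A is a phloroglucinol unit (O1, O5, O7). Its C6, which lies between the O5 and O7 phenols and para to O1, carries a 1,1-dimethylallyl group, that is, a quaternary benzylic carbon bearing two methyls and a vinyl group. The two stereocentres are adjacent: C2 (R, benzylic and oxygen-bearing) and C3 (R, carbinol alpha to the C4 ketone), with aryl and hydroxyl trans. Fragile elements are the ketol and β-aryloxy ketone of ring C (base opens O1–C2, epimerises or oxidises it), the C2 position activated by the electron-rich ring B (ionises in acid), and the terminal alkene (rules out hydrogenolysis and electrophilic oxidants, and can add a neighbouring phenol in strong acid). The real difficulties are two: a quaternary carbon at the most crowded ring position, where direct C-prenylation would give the linear isomer, and closure of ring C through O1 and not through O5, which is equally ortho to the ketone (the 6- versus 8-substituted problem). The key step uses the fact that the quaternary carbon on C6 of ring A sits exactly where the acetyl carbon of 2,4,6-trihydroxyacetophenone sits, flanked by the two oxygens that become O5 and O7. Its methyl and vinyl bonds can therefore be grown from that ketone carbon, and the oxygen para to it is singled out by symmetry as the future O1.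

## Logic of the disconnections

Target to epoxy ketone: in 21 the O1–C2 bond and the four acetal O–C bonds are cut, leading through 20 and 19 to 18. Ring C then arises by 6-endo opening of a trans epoxide at its benzylic carbon, and both stereocentres are inherited from the oxirane. The gain is that ring closure and all deprotections become one acid operation. The demand is that O1 must be free before O5, so O1 carries the most acid-labile acetal and the acid is applied in two grades.

Epoxy ketone to enone: the two C–O bonds of the oxirane in 18 are cut to give 17. This moves all absolute stereocontrol into one catalytic event on a planar E enone. The forward oxidant must be nucleophilic, so that the isolated vinyl group is left alone, and a chiral catalyst must select the enone face.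

Enone to ring A and ring B fragments: the C4–C4a (carbonyl–aryl) bond of 17 is cut, giving 16 (from 11) and 15. This is the convergent union of the two halves and avoids any Friedel–Crafts acylation of an acid-sensitive arene. The demand is that the only ring hydrogens of 11 lie between two metalation-directing acetal oxygens, and that 15 acylates once only.

Ring B fragment: the Cα=Cβ double bond of 15 is cut to 13 and 14, and the phenolic O–CH2 bond of 13 to 12. Both are routine; the olefination must give the E alkene.

Ring A protecting groups: the two aryl O–CH2 bonds of 11 are cut to 10, and 10 is traced to 9 by restoring the carbonate. This only exchanges the base-labile carbonate for acetals that survive lithiation and peroxide. The forward step must alkylate two hindered phenoxides flanking the quaternary carbon without touching the acetal on the para oxygen.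

Quaternary carbon: in 9 the methyl–C and vinyl–C bonds of the quaternary carbon are cut, going through 8 and 7 to 4, 5 and 6. The reverse prenyl group is thereby reduced to an aryl methyl ketone of a symmetric ring. The forward step must make 6 attack the fully substituted methide carbon of 8 faster than 8 loses a proton from a methyl group. The para oxygen must carry a group inert to Grignard reagents that can later direct lithiation and leave before the methoxymethyl groups. An acetal is therefore chosen in place of a bulky silyl ether, which would shield the neighbouring ring positions and would have to be exchanged.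

Precursor: the two carbonate O–C bonds of 4 are cut to 2 and 3, and the acetal O–C bond of 2 to 1. The demand is para-selective protection of 1, which rests on the two ortho hydroxyls being hydrogen-bonded to the acetyl group.

## Other disconnections considered

Alternative 1: The cut is the C3=C4 bond of the 2H-chromene A1. In the forward sense a ruthenium carbene catalyst would join the ring A styrene and the vinyl group of the O1-bound 1-arylallyl ether in triene A2, closing ring C with loss of ethylene.
- In its favour: O1–C2 and the C2 stereocentre exist before the ring closes, since branched enantioselective allylic etherification of a phenol is a mature route to such ethers. Closure therefore cannot drift to O5. Six-membered ring-closing metathesis onto a styrene is dependable, and the vinyl group on the quaternary carbon should stay out of it.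
- Against it here: A1 is two oxidation levels short at C3 and C4. The hydroxyl and ketone would have to be introduced by electrophilic oxidation of the chromene double bond in the presence of a terminal vinyl group, which cannot be relied on, and C3 would be set only by substrate control. Electron-rich 2-aryl-2H-chromenes can also open reversibly to ortho-quinone methides, which puts C2 at risk. Ring A with its reverse prenyl group must still be made and additionally vinylated at C4a.
- Comparison: on structure it addresses ring C only and leaves the quaternary carbon to another method. On mechanism the metathesis is more predictable than the methide trapping and is the better of the two in that respect, and it is the equal of the chosen plan in fixing closure through O1. On step economy it is worse: vinylation, etherification, metathesis and at least two oxidations against steps 7 to 9.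

Alternative 2: The cut runs through ring A (C5–C6, C7–C8, C4a–C5), back to cyclobutenone A4 and siloxyalkyne A5, which already carries the 1,1-dimethylallyl group. Heating would open A4 to a vinylketene, which adds to A5 (C5–C6 and C7–C8); 4π opening and 6π closure (C4a–C5) then give phenol A3 (Danheiser benzannulation).
- In its favour: the quaternary carbon is made on a small acyclic alkyne and not at the most crowded position of an arene. The pericyclic cascade places it between the two oxygens with built-in regiocontrol and no competing proton transfer. The three oxygens emerge each differently substituted. On oxygen differentiation and on mechanistic certainty this alternative is better than the chosen plan.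
- Against it here: neither A4 nor A5 is commercial, and A5 in particular needs a multi-step homologation to a sensitive ynol silyl ether. The ring being constructed is the one part of the target that can be bought with all three oxygens in place. The benzyl-type ether on O1 of A3 does not direct metalation, so the ortho-acylation problem returns.
- Comparison: on structure it forms one ring and three skeletal bonds against no ring and two bonds, but spends them on the cheapest part of the molecule. On mechanism it is equal or better. On step economy it is clearly worse, by roughly the length of the two partner syntheses.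

Alternative 3: The cut removes C3–C4 and O1–C2 together. The ortho-quinone methide released from salicyl alcohol A7 would add as a heterodiene to the E enol acetate A8 in an inverse-demand [4+2] cycloaddition to give chroman-3-yl acetate A6.
- In its favour: ring C, two bonds and both stereocentres form in one step. The trans relation follows from the E alkene by suprafacial addition, the electron-rich aryl group steers O1 to C2, and closure through O1 is fixed by the position of the hydroxymethyl group. In bonds, rings and stereocentres per step it is better than any single step of the chosen plan.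
- Against it here: A6 has C4 at the methylene level. A benzylic oxidation to the ketone would be needed on a substrate with three electron-rich rings and a vinyl group, followed by acetate removal from a base-sensitive ketol. Absolute control of such cycloadditions with β-acyloxystyrenes would be an extension of what is established. Acid release of the methide must coexist with three methoxymethyl ethers. A7 still presupposes ring A with its reverse prenyl group, plus a hydroxymethylation.
- Comparison: on structure it is the most convergent way to ring C but, like alternative 1, leaves the quaternary carbon unsolved. On mechanism the relative configuration is better secured than in the chosen plan, while the absolute configuration is less secure. On step economy the single constructive step is offset by the oxidation-level correction, so it is at best equal overall.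

Key step: step 3

Remark on the chemistry: the oxan-2-yl (THP) acetal carbon is carried as both configurations, so 2, 4, 7 to 11, 16 and 17 are racemic and 18 is a pair of epimers at that carbon only; the acetal is removed in step 9.

Step 1
Reactants: 1 2,4,6-trihydroxyacetophenone
Product: 2 1-[2,6-dihydroxy-4-(oxan-2-yloxy)phenyl]ethan-1-one
Conditions: 3,4-dihydro-2H-pyran (1.1 equiv), PPTS (5 mol %), THF–CH2Cl2, 0 °C → rt
Reagents that add atoms: 3,4-dihydro-2H-pyran, C1CC=COC1
Why: Acid-catalysed addition of a phenol to an enol ether (tetrahydropyranylation); the two ortho hydroxyls are hydrogen-bonded to the acetyl carbonyl and deactivated, so the para hydroxyl should react first, and the new acetal stereocentre is formed without control and is of no consequence.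

Step 2
Reactants: 2 1-[2,6-dihydroxy-4-(oxan-2-yloxy)phenyl]ethan-1-one; 3 di-tert-butyl dicarbonate
Product: 4 2,6-bis(tert-butoxycarbonyloxy)-4-(oxan-2-yloxy)acetophenone
Conditions: Boc2O (2.4 equiv), DMAP (10 mol %), i-Pr2NEt, CH2Cl2, 0 °C → rt
Reagents that add atoms: none
Why: DMAP-catalysed O-acylation converts both chelated phenols into tert-butyl carbonates; the acetal and the ketone are inert under these mildly basic conditions.

Step 3
Reactants: 4 2,6-bis(tert-butoxycarbonyloxy)-4-(oxan-2-yloxy)acetophenone; 5 methylmagnesium bromide; 6 vinylmagnesium bromide
Product: 9 tert-butyl 3-hydroxy-2-(2-methylbut-3-en-2-yl)-5-(oxan-2-yloxy)phenyl carbonate, via bromomagnesium tertiary alkoxide 7 (not isolated), via ortho-quinone methide 8 (not isolated)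
Conditions: MeMgBr (1.05 equiv), THF, −78 °C, 30 min; then CH2=CHMgBr (3 equiv), −78 → −20 °C; aq. NH4Cl
Reagents that add atoms: none
Why: Reagent 5 adds to the ketone carbonyl at −78 °C to give alkoxide 7, forming the first new C–C bond. On warming, the alkoxide attacks the neighbouring carbonate carbonyl, the tert-butoxycarbonyl group moves to the tertiary oxygen, and the freed phenoxide expels tert-butyl carbonate to give the dimethyl-substituted methide 8. Reagent 6 then adds to the exocyclic methide carbon in a 1,4-sense, which restores the aromatic ring and forms the vinyl bond of the quaternary carbon. The closest known reaction type is the organometallic-triggered generation of ortho-quinone methides from ortho-(tert-butoxycarbonyloxy)aryl aldehydes and ketones with in situ conjugate addition of a second organometallic, here at the demanding, fully substituted end of its scope. No ring is closed and no stereocentre is created. Chemoselectivity for the ketone over the carbonates rests on its higher electrophilicity at −78 °C and on using barely more than one equivalent of 5, so that no second methyl group is delivered to 8. The critical selectivity is vinyl addition against loss of a methyl proton from 8 (isomerisation to the isopropenylphenol), which is addressed by low temperature, a large excess of the small sp2 reagent already present when 8 forms, and the gain of aromaticity. There is no regiochemical choice because the two carbonates are related by the symmetry axis through the acetyl group; the second carbonate and the para acetal, which has no acidic hydrogen and is inert to Grignard reagents, remain as spectators.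

Step 4
Reactants: 9 tert-butyl 3-hydroxy-2-(2-methylbut-3-en-2-yl)-5-(oxan-2-yloxy)phenyl carbonate
Product: 11 2-[3,5-bis(methoxymethoxy)-4-(2-methylbut-3-en-2-yl)phenoxy]oxane, via resorcinol 10 (not isolated)
Conditions: NaOMe (2.3 equiv), DMF, 0 °C → rt; then MOMCl (3 equiv), 0 °C → rt
Reagents that add atoms: chloromethyl methyl ether, COCCl
Why: Methoxide deprotonates the phenol and cleaves the aryl carbonate by transesterification (aryloxide is the better leaving group), and the resulting bis-phenoxide of 10 is O-alkylated twice by the reactive chloromethyl ether (Williamson-type etherification); the acetal and the alkene are stable to base.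

Step 5
Reactants: 12 vanillin
Product: 13 3-methoxy-4-(methoxymethoxy)benzaldehyde
Conditions: MOMCl (1.3 equiv), i-Pr2NEt, CH2Cl2, 0 °C → rt
Reagents that add atoms: chloromethyl methyl ether, COCCl
Why: Williamson-type O-alkylation of the phenoxide; the aldehyde is untouched.

Step 6
Reactants: 13 3-methoxy-4-(methoxymethoxy)benzaldehyde; 14 diethyl {2-[methoxy(methyl)amino]-2-oxoethyl}phosphonate
Product: 15 (2E)-N-methoxy-3-[3-methoxy-4-(methoxymethoxy)phenyl]-N-methylprop-2-enamide
Conditions: NaH, THF, 0 °C → rt
Reagents that add atoms: none
Why: Horner–Wadsworth–Emmons olefination; the amide-stabilised phosphonate anion should give the E alkene with an aromatic aldehyde.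

Step 7
Reactants: 11 2-[3,5-bis(methoxymethoxy)-4-(2-methylbut-3-en-2-yl)phenoxy]oxane; 15 (2E)-N-methoxy-3-[3-methoxy-4-(methoxymethoxy)phenyl]-N-methylprop-2-enamide
Product: 17 (2E)-1-[2,4-bis(methoxymethoxy)-3-(2-methylbut-3-en-2-yl)-6-(oxan-2-yloxy)phenyl]-3-[3-methoxy-4-(methoxymethoxy)phenyl]prop-2-en-1-one, via aryllithium 16 (not isolated)
Conditions: n-BuLi (1.2 equiv), TMEDA, THF, 0 °C, 1 h; then 15, −78 → 0 °C; inverse quench into cold aq. NH4Cl
Reagents that add atoms: none
Why: Directed ortho-metalation: the only ring hydrogens of 11 lie between a methoxymethoxy and the oxanyloxy group, both of which coordinate lithium, and the two sites are equivalent by symmetry. The aryllithium adds to the Weinreb amide carbonyl to give a chelated tetrahedral adduct that releases the ketone only on work-up, so a single acylation and retention of the E geometry are expected.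

Step 8
Reactants: 17 (2E)-1-[2,4-bis(methoxymethoxy)-3-(2-methylbut-3-en-2-yl)-6-(oxan-2-yloxy)phenyl]-3-[3-methoxy-4-(methoxymethoxy)phenyl]prop-2-en-1-one
Product: 18 [(2R,3S)-3-[3-methoxy-4-(methoxymethoxy)phenyl]oxiran-2-yl][2,4-bis(methoxymethoxy)-3-(2-methylbut-3-en-2-yl)-6-(oxan-2-yloxy)phenyl]methanone
Conditions: poly-L-leucine, urea–H2O2, DBU, THF, rt
Reagents that add atoms: urea–hydrogen peroxide, NC(N)=O.OO
Why: Juliá–Colonna epoxidation: hydroperoxide adds to the β-carbon of the enone held on the helical polypeptide and the enolate closes the oxirane (Weitz–Scheffer mechanism). Poly-L-leucine is the antipode known to give the (αR,βS) trans epoxide of chalcones, and the nucleophilic oxidant should leave the isolated vinyl group and the base-stable acetals alone.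

Step 9
Reactants: 18 [(2R,3S)-3-[3-methoxy-4-(methoxymethoxy)phenyl]oxiran-2-yl][2,4-bis(methoxymethoxy)-3-(2-methylbut-3-en-2-yl)-6-(oxan-2-yloxy)phenyl]methanone
Product: 21 (2R,3R)-3,5,7-trihydroxy-2-(4-hydroxy-3-methoxyphenyl)-6-(2-methylbut-3-en-2-yl)-2,3-dihydro-4H-chromen-4-one, via hydroxy epoxy ketone 19 (not isolated), via tris(methoxymethyl) dihydroflavonol 20 (not isolated)
Conditions: TsOH·H2O (0.1 equiv), MeOH–CH2Cl2 (1:4), 0 °C → rt; then HCl (ca. 1.5 M in MeOH), 45 °C
Reagents that add atoms: none
Why: The oxanyl acetal is far more acid-labile than aryl methoxymethyl ethers, so only O1–H is free in 19. Acid-activated 6-endo opening of the epoxide at its benzylic carbon by that phenol, with inversion, sets C2 as R trans to the untouched C3 hydroxyl (R) and gives 20, and the stronger acid then removes the three methoxymethyl groups by acetal exchange.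

Compound list
1 | 2,4,6-trihydroxyacetophenone | CC(=O)c1c(O)cc(O)cc1O | starting material
2 | 1-[2,6-dihydroxy-4-(oxan-2-yloxy)phenyl]ethan-1-one | CC(=O)c1c(O)cc(OC2CCCCO2)cc1O | intermediate
3 | di-tert-butyl dicarbonate | CC(C)(C)OC(=O)OC(=O)OC(C)(C)C | starting material
4 | 2,6-bis(tert-butoxycarbonyloxy)-4-(oxan-2-yloxy)acetophenone | CC(=O)c1c(OC(=O)OC(C)(C)C)cc(OC2CCCCO2)cc1OC(=O)OC(C)(C)C | intermediate
5 | methylmagnesium bromide | C[Mg]Br | starting material
6 | vinylmagnesium bromide | C=C[Mg]Br | starting material
7 | bromomagnesium 2-[2,6-bis(tert-butoxycarbonyloxy)-4-(oxan-2-yloxy)phenyl]propan-2-olate (formed in the flask) | CC(C)(O[Mg]Br)c1c(OC(=O)OC(C)(C)C)cc(OC2CCCCO2)cc1OC(=O)OC(C)(C)C | intermediate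
8 | tert-butyl 5-oxo-3-(oxan-2-yloxy)-6-(propan-2-ylidene)cyclohexa-1,3-dien-1-yl carbonate (formed in the flask) | CC(C)=C1C(=O)C=C(OC2CCCCO2)C=C1OC(=O)OC(C)(C)C | intermediate
9 | tert-butyl 3-hydroxy-2-(2-methylbut-3-en-2-yl)-5-(oxan-2-yloxy)phenyl carbonate | C=CC(C)(C)c1c(O)cc(OC2CCCCO2)cc1OC(=O)OC(C)(C)C | intermediate
10 | 2-(2-methylbut-3-en-2-yl)-5-(oxan-2-yloxy)benzene-1,3-diol (formed in the flask) | C=CC(C)(C)c1c(O)cc(OC2CCCCO2)cc1O | intermediate
11 | 2-[3,5-bis(methoxymethoxy)-4-(2-methylbut-3-en-2-yl)phenoxy]oxane | C=CC(C)(C)c1c(OCOC)cc(OC2CCCCO2)cc1OCOC | intermediate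
12 | vanillin | COc1cc(C=O)ccc1O | starting material
13 | 3-methoxy-4-(methoxymethoxy)benzaldehyde | COCOc1ccc(C=O)cc1OC | intermediate
14 | diethyl {2-[methoxy(methyl)amino]-2-oxoethyl}phosphonate | CCOP(=O)(CC(=O)N(C)OC)OCC | starting material
15 | (2E)-N-methoxy-3-[3-methoxy-4-(methoxymethoxy)phenyl]-N-methylprop-2-enamide | CON(C)C(=O)/C=C/c1ccc(OCOC)c(OC)c1 | intermediate
16 | [2,4-bis(methoxymethoxy)-3-(2-methylbut-3-en-2-yl)-6-(oxan-2-yloxy)phenyl]lithium (formed in the flask) | C=CC(C)(C)c1c(OCOC)cc(OC2CCCCO2)c([Li])c1OCOC | intermediate
17 | (2E)-1-[2,4-bis(methoxymethoxy)-3-(2-methylbut-3-en-2-yl)-6-(oxan-2-yloxy)phenyl]-3-[3-methoxy-4-(methoxymethoxy)phenyl]prop-2-en-1-one | C=CC(C)(C)c1c(OCOC)cc(OC2CCCCO2)c(C(=O)/C=C/c3ccc(OCOC)c(OC)c3)c1OCOC | intermediate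
18 | [(2R,3S)-3-[3-methoxy-4-(methoxymethoxy)phenyl]oxiran-2-yl][2,4-bis(methoxymethoxy)-3-(2-methylbut-3-en-2-yl)-6-(oxan-2-yloxy)phenyl]methanone | C=CC(C)(C)c1c(OCOC)cc(OC2CCCCO2)c(C(=O)[C@@H]3O[C@H]3c4ccc(OCOC)c(OC)c4)c1OCOC | intermediate
19 | [6-hydroxy-2,4-bis(methoxymethoxy)-3-(2-methylbut-3-en-2-yl)phenyl][(2R,3S)-3-[3-methoxy-4-(methoxymethoxy)phenyl]oxiran-2-yl]methanone (formed in the flask) | C=CC(C)(C)c1c(OCOC)cc(O)c(C(=O)[C@@H]2O[C@H]2c3ccc(OCOC)c(OC)c3)c1OCOC | intermediate
20 | (2R,3R)-3-hydroxy-5,7-bis(methoxymethoxy)-2-[3-methoxy-4-(methoxymethoxy)phenyl]-6-(2-methylbut-3-en-2-yl)-2,3-dihydro-4H-chromen-4-one (formed in the flask) | C=CC(C)(C)c1c(OCOC)cc2c(c1OCOC)C(=O)[C@H](O)[C@@H](c1ccc(OCOC)c(OC)c1)O2 | intermediate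
21 | (2R,3R)-3,5,7-trihydroxy-2-(4-hydroxy-3-methoxyphenyl)-6-(2-methylbut-3-en-2-yl)-2,3-dihydro-4H-chromen-4-one | C=CC(C)(C)c1c(O)cc2c(c1O)C(=O)[C@H](O)[C@@H](c1ccc(O)c(OC)c1)O2 | target

Total step count: 9. Longest linear sequence: 7 steps (1 → 2 → 4 → 9 → 11 → 17 → 18 → 21); the branch 12 → 13 → 15 adds 2 steps.

Least certain steps

Step 3 (key step). The most likely failure is loss of a methyl proton from methide 8, giving the isopropenylphenol, because attack of 6 on a fully substituted carbon flanked by two ring oxygens is slow. Enolisation of the doubly ortho-substituted ketone by 5 in place of addition is a second possibility. The fallback sets out from 4 and comes back at 9. After the same addition of 5, the methide is intercepted with ethynylmagnesium bromide, a slimmer and far less basic sp carbanion, to give tert-butyl 3-hydroxy-2-(2-methylbut-3-yn-2-yl)-5-(oxan-2-yloxy)phenyl carbonate F1. The alkyne is then semihydrogenated (H2, Pd/CaCO3 poisoned with Pb(OAc)2, quinoline, EtOAc) to 9.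

Step 8. Poor facial selectivity or sluggish conversion is the likely problem, because the ketone aryl group carries two ortho substituents and is twisted out of conjugation, and ring B is electron-rich; both are unfavourable for binding on the polypeptide. The fallback sets the stereocentres on the ring B fragment before the union; it sets out from 13 and 11 and comes back at 18. Aldehyde 13 is olefinated with diethyl [2-(morpholin-4-yl)-2-oxoethyl]phosphonate (NaH, THF) to (2E)-3-[3-methoxy-4-(methoxymethoxy)phenyl]-1-(morpholin-4-yl)prop-2-en-1-one F2. This is epoxidised with t-BuOOH under Sm(O-i-Pr)3, BINOL and Ph3As=O to [(2R,3S)-3-[3-methoxy-4-(methoxymethoxy)phenyl]oxiran-2-yl](morpholin-4-yl)methanone F3. The BINOL antipode is chosen to give the (2R,3S) epoxide; (S)-BINOL is expected by analogy with enone epoxidation, but this assignment is from recall and should be checked. Aryllithium 16, generated from 11 as in step 7, is then acylated by F3 at −78 °C to give 18.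

Step 9. The likely failure is solvolytic opening of the epoxide by methanol, or ionisation at the ring B benzylic carbon, before the phenol closes the ring, which would cost material and stereochemical fidelity at C2. On prolonged heating, acid-induced addition of a freed phenol to the dimethylallyl double bond is a further risk. The fallback replaces the direct closure by a thiol relay; it sets out from 18 and comes back at 20. The oxanyl acetal alone is removed (PPTS, EtOH, rt) and 19 is isolated. Its epoxide is opened at the benzylic carbon with benzyl mercaptan (BF3·OEt2 cat., CH2Cl2, −40 °C) to (2S)-3-(benzylsulfanyl)-2-hydroxy-1-[6-hydroxy-2,4-bis(methoxymethoxy)-3-(2-methylbut-3-en-2-yl)phenyl]-3-[3-methoxy-4-(methoxymethoxy)phenyl]propan-1-one F4. Thiophilic activation with AgBF4 (CH2Cl2, 0 °C) should then let the single free phenol close ring C to 20, the trans isomer being the more stable. The acid stage of step 9 completes the route to 21.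

Step 7. Incomplete metalation at a position flanked by two acetal groups on a pentasubstituted ring is possible. So is loss of the enone by conjugate addition of the aryllithium or of the released amine. The fallback separates acylation from enone formation; it sets out from 11 and comes back at 17. Aryllithium 16 is quenched with N-methoxy-N-methylacetamide to 1-[2,4-bis(methoxymethoxy)-3-(2-methylbut-3-en-2-yl)-6-(oxan-2-yloxy)phenyl]ethan-1-one F5, which is condensed with 13 (KOH, EtOH, rt; Claisen–Schmidt condensation) to 17.

Step 1. Over-reaction to a bis-acetal or incomplete conversion is possible, because selectivity rests only on hydrogen-bond deactivation of the ortho hydroxyls. The fallback uses acidity-controlled silylation and a later exchange; it sets out from 1 and comes back at 4. Compound 1 is silylated at the para oxygen (TIPSCl, imidazole, DMF, 0 °C) to 1-(2,6-dihydroxy-4-{[tri(propan-2-yl)silyl]oxy}phenyl)ethan-1-one F6. This is converted with 3 and DMAP into 2,6-bis(tert-butoxycarbonyloxy)-4-{[tri(propan-2-yl)silyl]oxy}acetophenone F7. Desilylation under buffered fluoride (TBAF, AcOH, THF, 0 °C) gives 2,6-bis(tert-butoxycarbonyloxy)-4-hydroxyacetophenone F8, whose only free hydroxyl is tetrahydropyranylated as in step 1 to give 4.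

## Further compounds

F1 | step 3 | tert-butyl 3-hydroxy-2-(2-methylbut-3-yn-2-yl)-5-(oxan-2-yloxy)phenyl carbonate | C#CC(C)(C)c1c(O)cc(OC2CCCCO2)cc1OC(=O)OC(C)(C)C
F2 | step 8 | (2E)-3-[3-methoxy-4-(methoxymethoxy)phenyl]-1-(morpholin-4-yl)prop-2-en-1-one | O=C(/C=C/c1ccc(OCOC)c(OC)c1)N1CCOCC1
F3 | step 8 | [(2R,3S)-3-[3-methoxy-4-(methoxymethoxy)phenyl]oxiran-2-yl](morpholin-4-yl)methanone | O=C([C@@H]1O[C@H]1c2ccc(OCOC)c(OC)c2)N3CCOCC3
F4 | step 9 | (2S)-3-(benzylsulfanyl)-2-hydroxy-1-[6-hydroxy-2,4-bis(methoxymethoxy)-3-(2-methylbut-3-en-2-yl)phenyl]-3-[3-methoxy-4-(methoxymethoxy)phenyl]propan-1-one (both epimers at C3) | C=CC(C)(C)c1c(OCOC)cc(O)c(C(=O)[C@H](O)C(SCc2ccccc2)c2ccc(OCOC)c(OC)c2)c1OCOC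
F5 | step 7 | 1-[2,4-bis(methoxymethoxy)-3-(2-methylbut-3-en-2-yl)-6-(oxan-2-yloxy)phenyl]ethan-1-one | C=CC(C)(C)c1c(OCOC)cc(OC2CCCCO2)c(C(C)=O)c1OCOC
F6 | step 1 | 1-(2,6-dihydroxy-4-{[tri(propan-2-yl)silyl]oxy}phenyl)ethan-1-one | CC(=O)c1c(O)cc(O[Si](C(C)C)(C(C)C)C(C)C)cc1O
F7 | step 1 | 2,6-bis(tert-butoxycarbonyloxy)-4-{[tri(propan-2-yl)silyl]oxy}acetophenone | CC(=O)c1c(OC(=O)OC(C)(C)C)cc(O[Si](C(C)C)(C(C)C)C(C)C)cc1OC(=O)OC(C)(C)C
F8 | step 1 | 2,6-bis(tert-butoxycarbonyloxy)-4-hydroxyacetophenone | CC(=O)c1c(OC(=O)OC(C)(C)C)cc(O)cc1OC(=O)OC(C)(C)C
A1 | alternative 1 | (2S)-5,7-bis(methoxymethoxy)-2-[3-methoxy-4-(methoxymethoxy)phenyl]-6-(2-methylbut-3-en-2-yl)-2H-chromene | C=CC(C)(C)c1c(OCOC)cc2c(c1OCOC)C=C[C@@H](c1ccc(OCOC)c(OC)c1)O2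
A2 | alternative 1 | 1-ethenyl-2-{[(1S)-1-[3-methoxy-4-(methoxymethoxy)phenyl]prop-2-en-1-yl]oxy}-4,6-bis(methoxymethoxy)-5-(2-methylbut-3-en-2-yl)benzene | C=CC(C)(C)c1c(OCOC)cc(O[C@@H](C=C)c2ccc(OCOC)c(OC)c2)c(C=C)c1OCOC
A3 | alternative 2 | 5-[(4-methoxyphenyl)methoxy]-2-(2-methylbut-3-en-2-yl)-3-{[tri(propan-2-yl)silyl]oxy}phenol | C=CC(C)(C)c1c(O)cc(OCc2ccc(OC)cc2)cc1O[Si](C(C)C)(C(C)C)C(C)C
A4 | alternative 2 | 3-[(4-methoxyphenyl)methoxy]cyclobut-2-en-1-one | O=C1C=C(OCc2ccc(OC)cc2)C1
A5 | alternative 2 | [(3,3-dimethylpent-4-en-1-yn-1-yl)oxy]tri(propan-2-yl)silane | C=CC(C)(C)C#CO[Si](C(C)C)(C(C)C)C(C)C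
A6 | alternative 3 | (2R,3S)-5,7-bis(methoxymethoxy)-2-[3-methoxy-4-(methoxymethoxy)phenyl]-6-(2-methylbut-3-en-2-yl)-3,4-dihydro-2H-chromen-3-yl acetate | C=CC(C)(C)c1c(OCOC)cc2c(c1OCOC)C[C@H](OC(C)=O)[C@@H](c1ccc(OCOC)c(OC)c1)O2
A7 | alternative 3 | 2-(hydroxymethyl)-3,5-bis(methoxymethoxy)-4-(2-methylbut-3-en-2-yl)phenol | C=CC(C)(C)c1c(OCOC)cc(O)c(CO)c1OCOC
A8 | alternative 3 | (E)-2-[3-methoxy-4-(methoxymethoxy)phenyl]ethenyl acetate | CC(=O)O/C=C/c1ccc(OCOC)c(OC)c1
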